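## Retrosynthetic overview

- **Feature the strategy rests on** (indene numbering: C2 ketone between methyl-bearing C1 and C3, trans ring fusion C3a/C7a, C4 with Et and CO2H, C5 with Et and (E)-styryl, C6=C7 with Me on C7): the two ethyl groups on the adjacent quaternary carbons C4 and C5 are cis, and CO2H and the styryl carbon are cis on the other face. The ethyls are therefore read as the cut ends of a cyclohexene fused at C4–C5, and CO2H plus the styryl carbon as a γ-lactone.
- **Key disconnection:** both C–CH2 bonds at C4 and C5, by Diels–Alder addition of butadiene to the lactone-bearing double bond of a methyl quinone lactone. This gives a propellane enedione; the sacrificial cyclohexene is the only ring closed in that step.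
- **Cyclopentanone:** C7a–C1 by Mukaiyama–Michael addition of the pentan-3-one enol silane, C3–C3a by aldol condensation; Li/NH3 sets the trans ring fusion and reduces the C6 ketone, and the C6 carbinol is dehydrated to C6=C7.
- **Ethyl groups and side chains:** the cyclohexene is cut (OsO4/NaIO4) and both CH2CHO arms are reduced to ethyl before any other alkene exists. The lactone is opened last: C4–CO2H is held as the allyl ester, C5–CH2OH is oxidised to CHO and olefinated with diethyl benzylphosphonate.
- **Ring order:** benzene ring (bought) → lactone (step 4) → quinone (step 6) → cyclohexene (step 7, cut in step 11) → cyclopentenone (step 10).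

Key step: step 7

Remarks before the steps:
- Indene numbering of the target is used for every compound from the Diels–Alder adduct on. "Upper face" is the face of the butadiene-derived carbons (the future ethyl groups); "lower face" is the face of the lactone.
- Assumption: the facial sense of the pybox–samarium catalyst on this quinone lactone is fixed by a trial run; the ligand enantiomer that furnishes adduct 12 is the one used.
- 2,5-Dimethoxytoluene (the dimethyl ether of methylhydroquinone), buta-1,3-diene, pentan-3-one and diethyl benzylphosphonate are bought.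

## Route

Step 1
Reactants: 1 2,5-dimethoxytoluene
Product: 2 1-bromo-2,5-dimethoxy-4-methylbenzene
Conditions: NBS, MeCN, 0 °C → rt
Reagents that add atoms: N-bromosuccinimide, O=C1CCC(=O)N1Br
Why: Electrophilic aromatic bromination should go para to the methyl group and ortho to a methoxy group, the most activated and least hindered position.

Step 2
Reactants: 2 1-bromo-2,5-dimethoxy-4-methylbenzene
Product: 4 N,N-diethyl-2,5-dimethoxy-4-methylbenzamide, via aryllithium 3 (not isolated)
Conditions: n-BuLi, THF, −78 °C; then Et2NCOCl, −78 °C → rt
Reagents that add atoms: N,N-diethylcarbamoyl chloride, CCN(CC)C(Cl)=O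
Why: Bromine–lithium exchange gives the aryllithium, which is acylated by the carbamoyl chloride without over-addition to the tertiary amide at low temperature.

Step 3
Reactants: 4 N,N-diethyl-2,5-dimethoxy-4-methylbenzamide
Product: 6 N,N-diethyl-2-formyl-3,6-dimethoxy-4-methylbenzamide, via ortho-lithiated amide 5 (not isolated)
Conditions: s-BuLi, TMEDA, THF, −78 °C; DMF; H2O
Reagents that add atoms: N,N-dimethylformamide, CN(C)C=O
Why: Directed ortho-metalation; the only free position ortho to the amide is also ortho to a methoxy group, so lithiation there is cooperative, and DMF formylates the aryllithium.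

Step 4
Reactants: 6 N,N-diethyl-2-formyl-3,6-dimethoxy-4-methylbenzamide
Product: 8 4,7-dimethoxy-5-methylisobenzofuran-1(3H)-one, via hydroxymethyl amide 7 (not isolated)
Conditions: NaBH4, MeOH, 0 °C; then 6 M HCl, 60 °C
Reagents that add atoms: none
Why: Borohydride reduces the aldehyde, and the ortho-hydroxymethyl benzamide lactonises under acid with loss of diethylamine (standard phthalide synthesis), which places the lactone C=O para to the methyl group.

Step 5
Reactants: 8 4,7-dimethoxy-5-methylisobenzofuran-1(3H)-one
Product: 9 4,7-dihydroxy-5-methylisobenzofuran-1(3H)-one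
Conditions: BBr3, CH2Cl2, −78 → 0 °C; H2O
Reagents that add atoms: none
Why: Lewis-acid cleavage of both aryl methyl ethers by boron tribromide; the phthalide lactone is retained.

Step 6
Reactants: 9 4,7-dihydroxy-5-methylisobenzofuran-1(3H)-one
Product: 10 5-methyl-4,7-dioxo-4,7-dihydroisobenzofuran-1(3H)-one (quinone lactone)
Conditions: Ag2O, MgSO4, CH2Cl2, rt, dark; filtered and used at once
Reagents that add atoms: none
Why: Two-electron oxidation of the hydroquinone by silver(I) oxide under anhydrous, neutral conditions should give the water-sensitive acyl quinone without hydration.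

Step 7
Reactants: 10 quinone lactone; 11 buta-1,3-diene
Product: 12 Diels–Alder adduct (propellane enedione: cyclohexene fused at C4–C5 on the upper face and γ-lactone C4–C(=O)–O–CH2–C5 on the lower face)
Conditions: Sm(OTf)3 (10 mol %), Ph-pybox (12 mol %, enantiomer as required for adduct 12), 4 Å MS, THF/CH2Cl2, −78 → −40 °C, butadiene (10 equiv)
Reagents that add atoms: none
Why: Concerted, suprafacial [4+2] cycloaddition (Diels–Alder reaction) of s-cis butadiene to the C3a=C7a double bond of 10 (phthalide numbering) forms the two C–CH2 bonds at once and thereby closes the only new ring, the cyclohexene, in a single intermolecular cycloaddition. The closest known reaction type is the lanthanide–pybox-catalysed enantioselective Diels–Alder reaction of 2-alkoxycarbonyl-1,4-benzoquinones, in which the metal is held in a chelate by the ester and the neighbouring quinone carbonyl. Both new stereocentres (future C4 and C5) are quaternary and are cis by necessity, because the diene adds to one face of the planar dienophile; which face is decided by the ligand, which screens the other face of the chelated lactone–quinone plane. The step needs site selectivity for the lactone-bearing double bond over the methyl-bearing one, and the substrate secures it: that double bond carries three carbonyl groups, is the one activated by the samarium chelate between the lactone C=O and the C7 C=O, and is tied back in the five-membered ring, whereas the other double bond is deactivated by its methyl group. Regiochemistry and endo/exo selectivity are not at issue with unsubstituted butadiene, and the adduct cannot aromatise because both ring-fusion carbons are quaternary.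

Step 8
Reactants: 13 pentan-3-one
Product: 14 (Z)-trimethyl(pent-2-en-3-yloxy)silane
Conditions: TMSOTf, Et3N, CH2Cl2, 0 °C
Reagents that add atoms: trimethylsilyl trifluoromethanesulfonate, C[Si](C)(C)OS(=O)(=O)C(F)(F)F
Why: Soft enolisation and O-silylation of the symmetrical ketone gives the enol silane, whose double-bond geometry is of no consequence here.

Step 9
Reactants: 12 Diels–Alder adduct; 14 (Z)-trimethyl(pent-2-en-3-yloxy)silane
Product: 16 triketone Michael adduct (3-oxopentan-2-yl group on the lower face of C7a; epimer mixture at C7 and at the side-chain CH), via C6 silyl enol ether 15 (not isolated)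
Conditions: 14 (1.5 equiv), HNTf2 (5 mol %), CH2Cl2, −78 °C; then 1 M HCl, THF, 0 °C
Reagents that add atoms: none
Why: Mukaiyama–Michael addition in which the silylium catalyst formed in situ activates the C6 carbonyl (the more basic one, since the C3a carbonyl is flanked by the lactone acyl group) and the enol silane attacks the unsubstituted β-carbon C7a instead of methyl-bearing C7; the nucleophile should enter from the lower face, past the flat lactone carbonyl on C4 and away from the allylic CH2 of the cyclohexene that folds over the upper face, which sets C7a, while C7 and the side-chain carbon are epimerisable and left undefined.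

Step 10
Reactants: 16 triketone Michael adduct
Product: 18 cyclopentenone (C3=C3a enone with C2 ketone; C6 ketone; C7a–H and the C1 and C7 methyl groups on the upper face), via C3a aldol 17 (not isolated)
Conditions: KOtBu (0.2 equiv), t-BuOH/THF, rt
Reagents that add atoms: none
Why: Base-mediated intramolecular aldol condensation of the 1,4-diketone (ethyl-ketone enolate carbon C3 onto the C3a ketone, then E1cB loss of water) closes the cyclopentenone; the hindered alkoxide avoids retro-Claisen opening of the β-keto lactone, ring closure takes C7a out of the α-position of a ketone and so fixes it, and C1 and C7 settle to the more stable methyl orientations.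

Step 11
Reactants: 18 cyclopentenone
Product: 20 dialdehyde (CH2CHO arms on C4 and C5), via cis-diol 19 (not isolated)
Conditions: OsO4 (2 mol %), NaIO4, 2,6-lutidine, dioxane/H2O, rt
Reagents that add atoms: osmium tetroxide, O=[Os](=O)(=O)=O; sodium periodate, [Na+].[O-]I(=O)(=O)=O
Why: Lemieux–Johnson oxidation; osmium tetroxide should dihydroxylate only the electron-rich disubstituted cyclohexene (the tetrasubstituted enone double bond is electron-poor and hindered), and periodate cleaves the diol to the two aldehyde arms.

Step 12
Reactants: 20 dialdehyde
Product: 21 bis(tosylhydrazone)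
Conditions: TsNHNH2 (2.1 equiv), THF, rt
Reagents that add atoms: 4-methylbenzenesulfonohydrazide, Cc1ccc(cc1)S(=O)(=O)NN
Why: Hydrazone condensation occurs at the two unhindered aldehydes much faster than at the neopentyl C6 ketone or the tetrasubstituted enone carbonyl.

Step 13
Reactants: 21 bis(tosylhydrazone)
Product: 23 4,5-diethyl enone lactone, via N-boryl sulfonylhydrazine 22 (not isolated)
Conditions: catecholborane (2.4 equiv), CHCl3, 0 °C; then NaOAc·3H2O, reflux
Reagents that add atoms: none
Why: Tosylhydrazone reduction with catecholborane: hydroboration of each C=N, acetate-induced loss of sulfinate and extrusion of N2 from the alkyl diazene leave a methyl group, so both CH2CH=N arms become the cis ethyl groups; a cyclic s-trans enone is not conjugate-reduced by this borane.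

Step 14
Reactants: 23 4,5-diethyl enone lactone
Product: 25 trans-fused hydroxy ketone lactone (C3a–H lower face, C7a–H upper face, equatorial C6–OH trans to the C7 methyl group), via dilithium enolate alkoxide 24 (not isolated)
Conditions: Li (8 equiv), NH3(l)/THF, t-BuOH (5 equiv), −78 → −33 °C; NH4Cl
Reagents that add atoms: none
Why: Dissolving-metal (Birch-type) reduction; the enone takes up two electrons and C3a is protonated axially, anti to C7a–H, which should give the trans-fused hydrindanone as its C2 enolate (thereby protected from further reduction), while the saturated C6 ketone is reduced to the more stable equatorial carbinol trans to the C7 methyl group; C3 is set on quenching the enolate and is equilibrated later.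

Step 15
Reactants: 25 trans-fused hydroxy ketone lactone
Product: 27 keto lactone with C6=C7 double bond, via C6 sulfamate 26 (not isolated)
Conditions: Burgess reagent, toluene, rt → 80 °C
Reagents that add atoms: none
Why: Burgess dehydration; the sulfamate ester undergoes thermal syn elimination through the only β-hydrogen (C7–H, cis to the equatorial C6–O), which should give the trisubstituted C6=C7 alkene without a free cation next to quaternary C5.

Step 16
Reactants: 27 keto lactone with C6=C7 double bond
Product: 29 hydroxy allyl ester (C4–CO2allyl and C5–CH2OH), via potassium hydroxy carboxylate 28 (not isolated)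
Conditions: KOH (1.2 equiv), MeOH/H2O, 65 °C; evaporate; allyl bromide, DMF, rt
Reagents that add atoms: potassium hydroxide, [K+].[OH-]; allyl bromide, C=CCBr
Why: Saponification opens the γ-lactone to a carboxylate that cannot relactonise while it is a salt, and O-alkylation with allyl bromide gives the ester; the hydroxide also equilibrates C1 and C3 to the pseudo-equatorial methyl orientations of the target.

Step 17
Reactants: 29 hydroxy allyl ester
Product: 30 aldehyde allyl ester (C5–CHO)
Conditions: Dess–Martin periodinane, pyridine, CH2Cl2, 0 °C → rt
Reagents that add atoms: none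
Why: Dess–Martin oxidation of the neopentyl primary alcohol to a non-enolisable aldehyde under buffered conditions that give no chance for acid-catalysed relactonisation.

Step 18
Reactants: 30 aldehyde allyl ester; 31 diethyl benzylphosphonate
Product: 33 dinorspiculoic acid A allyl ester, via sodium phosphonate carbanion 32 (not isolated)
Conditions: 31, NaH, THF, 0 °C; then 30, 0 → 50 °C
Reagents that add atoms: none
Why: Horner–Wadsworth–Emmons olefination with the benzylphosphonate anion should give the (E)-styrene through the trans-oxaphosphetane, and the hindered C2 ketone does not compete with the aldehyde.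

Step 19
Reactants: 33 dinorspiculoic acid A allyl ester
Product: 34 dinorspiculoic acid A
Conditions: Pd(PPh3)4 (5 mol %), morpholine, THF, rt; dilute citric acid work-up
Reagents that add atoms: none
Why: Palladium(0)-catalysed allyl transfer to morpholine (Tsuji–Trost deallylation) frees the hindered carboxylic acid without hydrolytic or strongly acidic conditions that could affect the ketone or the alkenes.

## Compound list

1 | 2,5-dimethoxytoluene | COc1ccc(OC)c(C)c1 | starting material
2 | 1-bromo-2,5-dimethoxy-4-methylbenzene | COc1cc(C)c(OC)cc1Br | intermediate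
3 | (2,5-dimethoxy-4-methylphenyl)lithium | [Li]c1cc(OC)c(C)cc1OC | intermediate
4 | N,N-diethyl-2,5-dimethoxy-4-methylbenzamide | CCN(CC)C(=O)c1cc(OC)c(C)cc1OC | intermediate
5 | ortho-lithiated amide (Li between the amide and a methoxy group) | [Li]c1c(OC)c(C)cc(OC)c1C(=O)N(CC)CC | intermediate
6 | N,N-diethyl-2-formyl-3,6-dimethoxy-4-methylbenzamide | CCN(CC)C(=O)c1c(C=O)c(OC)c(C)cc1OC | intermediate
7 | N,N-diethyl-2-(hydroxymethyl)-3,6-dimethoxy-4-methylbenzamide | CCN(CC)C(=O)c1c(CO)c(OC)c(C)cc1OC | intermediate
8 | 4,7-dimethoxy-5-methylisobenzofuran-1(3H)-one | O=C1OCc2c1c(OC)cc(C)c2OC | intermediate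
9 | 4,7-dihydroxy-5-methylisobenzofuran-1(3H)-one | O=C1OCc2c1c(O)cc(C)c2O | intermediate
10 | 5-methyl-4,7-dioxo-4,7-dihydroisobenzofuran-1(3H)-one (quinone lactone) | O=C1OCC2=C1C(=O)C=C(C)C2=O | intermediate
11 | buta-1,3-diene | C=CC=C | starting material
12 | Diels–Alder adduct: propellane enedione, cyclohexene on the upper face and γ-lactone on the lower face of C4–C5 | C1=CC[C@@]2(CO3)C(=O)C(C)=CC(=O)[C@]2(C1)C3=O | intermediate
13 | pentan-3-one | CCC(=O)CC | starting material
14 | (Z)-trimethyl(pent-2-en-3-yloxy)silane | C/C=C(/CC)O[Si](C)(C)C | intermediate
15 | C6 trimethylsilyl enol ether of the Michael adduct (side chain on the lower face of C7a; side-chain CH epimers) | C1=CC[C@@]2(CO3)C(O[Si](C)(C)C)=C(C)[C@H](C(C)C(=O)CC)C(=O)[C@]2(C1)C3=O | intermediate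
16 | triketone Michael adduct (C7a–H upper face; epimers at C7 and the side-chain CH) | C1=CC[C@@]2(CO3)C(=O)C(C)[C@H](C(C)C(=O)CC)C(=O)[C@]2(C1)C3=O | intermediate
17 | C3a aldol (β-hydroxy ketone, diastereomer mixture) | C1=CC[C@@]2(CO3)C(=O)C(C)[C@H]4C(O)(C(C)C(=O)C4C)[C@]2(C1)C3=O | intermediate
18 | cyclopentenone: C3=C3a enone, C6 ketone, C7a–H and the C1 and C7 methyls on the upper face | C1=CC[C@@]2(CO3)C(=O)[C@@H](C)[C@H]4C(=C(C)C(=O)[C@@H]4C)[C@]2(C1)C3=O | intermediate
19 | cis-diol of 18 at the former cyclohexene carbons (either face) | OC1C[C@@]2(CO3)C(=O)[C@@H](C)[C@H]4C(=C(C)C(=O)[C@@H]4C)[C@]2(CC1O)C3=O | intermediate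
20 | dialdehyde: CH2CHO on C4 and on C5 (upper face) | O=CC[C@@]1(CO2)C(=O)[C@@H](C)[C@H]3C(=C(C)C(=O)[C@@H]3C)[C@]1(CC=O)C2=O | intermediate
21 | bis(tosylhydrazone) of 20 | Cc5ccc(cc5)S(=O)(=O)NN=CC[C@@]1(CO2)C(=O)[C@@H](C)[C@H]3C(=C(C)C(=O)[C@@H]3C)[C@]1(CC=NNS(=O)(=O)c4ccc(C)cc4)C2=O | intermediate
22 | bis(N-catecholboryl-N′-tosylhydrazine) | Cc5ccc(cc5)S(=O)(=O)NN(B6Oc7ccccc7O6)CC[C@@]1(CO2)C(=O)[C@@H](C)[C@H]3C(=C(C)C(=O)[C@@H]3C)[C@]1(CCN(NS(=O)(=O)c4ccc(C)cc4)B8Oc9ccccc9O8)C2=O | intermediate
23 | 4,5-diethyl enone lactone (C3=C3a enone, C6 ketone) | CC[C@@]1(CO2)C(=O)[C@@H](C)[C@H]3C(=C(C)C(=O)[C@@H]3C)[C@]1(CC)C2=O | intermediate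
24 | dilithium salt of the trans-fused C2 enolate and C6 alkoxide | CC[C@@]1(CO2)[C@H]([O-])[C@@H](C)[C@H]3[C@@H](C(C)=C([O-])[C@@H]3C)[C@]1(CC)C2=O.[Li+].[Li+] | intermediate
25 | trans-fused hydroxy ketone lactone (C3a–H lower, C7a–H upper, C6–OH lower and equatorial; a C3 epimer converges in step 16) | CC[C@@]1(CO2)[C@H](O)[C@@H](C)[C@H]3[C@@H]([C@@H](C)C(=O)[C@@H]3C)[C@]1(CC)C2=O | intermediate
26 | C6 N-(methoxycarbonyl)sulfamate, triethylammonium salt | CC[C@@]1(CO2)[C@H](OS(=O)(=O)[N-]C(=O)OC)[C@@H](C)[C@H]3[C@@H]([C@@H](C)C(=O)[C@@H]3C)[C@]1(CC)C2=O.CC[NH+](CC)CC | intermediate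
27 | trans-fused keto lactone with C6=C7 double bond | CC[C@@]1(CO2)C=C(C)[C@H]3[C@@H]([C@@H](C)C(=O)[C@@H]3C)[C@]1(CC)C2=O | intermediate
28 | potassium salt of the C5-hydroxymethyl C4-carboxylate | CC[C@@]1(CO)C=C(C)[C@H]2[C@@H]([C@@H](C)C(=O)[C@@H]2C)[C@]1(CC)C(=O)[O-].[K+] | intermediate
29 | hydroxy allyl ester (C5–CH2OH, C4–CO2allyl) | CC[C@@]1(CO)C=C(C)[C@H]2[C@@H]([C@@H](C)C(=O)[C@@H]2C)[C@]1(CC)C(=O)OCC=C | intermediate
30 | aldehyde allyl ester (C5–CHO) | CC[C@@]1(C=O)C=C(C)[C@H]2[C@@H]([C@@H](C)C(=O)[C@@H]2C)[C@]1(CC)C(=O)OCC=C | intermediate
31 | diethyl benzylphosphonate | CCOP(=O)(Cc1ccccc1)OCC | starting material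
32 | sodium salt of the benzylphosphonate carbanion | CCOP(=O)(OCC)[CH-]c1ccccc1.[Na+] | intermediate
33 | dinorspiculoic acid A allyl ester | CC[C@@]1(/C=C/c2ccccc2)C=C(C)[C@H]3[C@@H]([C@@H](C)C(=O)[C@@H]3C)[C@]1(CC)C(=O)OCC=C | intermediate
34 | dinorspiculoic acid A | CC[C@@]1(/C=C/c2ccccc2)C=C(C)[C@H]2[C@@H]([C@@H](C)C(=O)[C@@H]2C)[C@]1(CC)C(=O)O | target

## Step count and risks

Total step count: 19. Longest linear sequence: 18 steps (steps 1–7 and 9–19, from 1 to 34); step 8 is a one-step branch.

Steps most likely to fail:

1. **Step 9 (together with the ring closure in step 10).** The two faces of the enedione differ only in a cyclohexene against a γ-lactone, so the enol silane may add with poor or reversed facial selectivity at C7a. C7a may also epimerise through the C3a enolate before the aldol closes. The fallback delivers hydrogen instead of carbon to the accessible face and is therefore stereocomplementary. It sets out from 15, kept as the silyl enol ether by quenching step 9 with triethylamine instead of acid. Saegusa–Ito oxidation (Pd(OAc)2, MeCN, rt) should give the tetrasubstituted enedione that carries the 3-oxopentan-2-yl group on sp2 C7a, the tetrasubstituted enedione F1. Zinc in acetic acid then reduces the enedione, and ketonisation protonates C7a from the face that the carbon nucleophile had preferred, which leaves the side chain on the opposite face. The sequence comes back to the route at 16.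

2. **Step 14.** The hindered, enolisable C6 ketone may be reduced only in part, because some of it is masked as its enolate by lithium amide. Alternatively the excess metal needed to force its reduction may attack the lactone carbonyl. Either process gives mixtures at C6 or ring-opened material. The fallback changes from dehydration of a carbinol to reduction of an enol triflate and sets out from 23. Only the enone is reduced (Li, 2.2 equiv, NH3/THF, t-BuOH, −78 °C), and the crude mixture is oxidised with Dess–Martin periodinane to the single trans-fused diketone F2. Ethylene glycol with TsOH (benzene, water separator) should ketalise only the cyclopentanone, since the C6 ketone is flanked by a quaternary carbon, giving C2 dioxolane F3. KHMDS and N-phenyltriflimide (THF, −78 °C) give C6 enol triflate F4, and Pd(OAc)2/PPh3 with HCO2H and Bu3N (DMF, 60 °C) gives alkene ketal F5. Dilute HCl in THF removes the ketal, and the sequence comes back to the route at 27, so that step 15 is not needed.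

3. **Step 7.** The lactone and quinone carbonyls of 10 are held in a fused five-membered ring and offer the metal a wider bite than an open β-keto ester. Enantioface selection may therefore be low, and an uncatalysed background reaction or addition at the methyl-bearing double bond may compete. The fallback replaces asymmetric catalysis by resolution and sets out from 10 and 11. The thermal cycloaddition (toluene, rt → 40 °C) gives racemic adduct, and preparative chromatography on a chiral stationary phase removes the mirror-image adduct F6. The sequence comes back to the route at 12.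

Further compounds
F1 | step 9 | tetrasubstituted enedione with the 3-oxopentan-2-yl group on C7a | C1=CC[C@@]2(CO3)C(=O)C(C)=C(C(C)C(=O)CC)C(=O)[C@]2(C1)C3=O
F2 | step 14 | trans-fused C2,C6-diketone lactone | CC[C@@]1(CO2)C(=O)[C@@H](C)[C@H]3[C@@H]([C@@H](C)C(=O)[C@@H]3C)[C@]1(CC)C2=O
F3 | step 14 | C2 ethylene ketal of the diketone lactone | CC[C@@]1(CO2)C(=O)[C@@H](C)[C@H]3[C@@H]([C@@H](C)C4(OCCO4)[C@@H]3C)[C@]1(CC)C2=O
F4 | step 14 | C6 enol triflate of the C2 ketal | CC[C@@]1(CO2)C(OS(=O)(=O)C(F)(F)F)=C(C)[C@H]3[C@@H]([C@@H](C)C4(OCCO4)[C@@H]3C)[C@]1(CC)C2=O
F5 | step 14 | C6=C7 alkene C2 ketal | CC[C@@]1(CO2)C=C(C)[C@H]3[C@@H]([C@@H](C)C4(OCCO4)[C@@H]3C)[C@]1(CC)C2=O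
F6 | step 7 | mirror-image Diels–Alder adduct | C1=CC[C@]2(CO3)C(=O)C(C)=CC(=O)[C@@]2(C1)C3=O
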